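## Strategy

- Locants: C1–C10 are the carbons of the ten-membered ring (C5 and C10 joined through the ether oxygen, CO2Me on C4, CH3 on C10). C11 (on C7) carries the exocyclic C13 and the lactone carbonyl C12; the lactone oxygen sits on C6 and the epoxy ester on C8.
- Cuts: first the C8 ester (epoxy acid); then, in one retro-step, the C5–C6 bond, the lactone O–C12 bond and the C3=C4 double bond (back to a C3 acetate and a C6 aldehyde); then C7–C8 (allylboration), O–C5 (enol ether closure) and C3–C4 (aldol). This ends at (S)-linalool, methyl 3,3-dimethoxypropanoate, methyl acrylate, a silyloxyacetaldehyde and tiglic acid.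
- Enabling feature: C5 is at once the bridgehead ether carbon and the neighbour of C4 in the C3=C4–CO2Me unit. In the seven-membered enol ether (O, C5=C4, C3, C2, C1, C10) it is therefore the β-carbon of a cyclic β-alkoxyacrylate with a leaving group at C3, and the adjacent lactone carbinol C6 can be delivered as a ketyl.
- Forward order: the oxepene is closed first, the chain C8–C7(–C11)–C6 is attached by allylboration, the oxepane (O, C5–C10) and the γ-lactone close together in the key step, and the epoxy ester goes on last.
- Stereochemistry: C10 from (S)-linalool; C7 and C8 together in the syn-allylboration (chiral acid for the C8 face); C5 from C10 through the tether and C6 in the ketyl addition; both epoxide carbons from a Sharpless epoxidation.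

Key step: step 16

Remark: C3 (and C4 in the aldol adduct) is carried as a mixture of epimers, because both centres are trigonal in the target. The (S)-TRIP antipode in step 12 is chosen on the assumption that the (R)-acid directs allyl transfer to the Re face of simple aldehydes.

## Route

Step 1
Reactants: 1 (S)-(+)-linalool
Product: 3 (3S)-3,7-dimethyloct-6-ene-1,3-diol, via B-alkyl-9-BBN adduct 2 (not isolated)
Conditions: 9-BBN (1.3 equiv), THF, 0 °C → rt; NaOH aq, H2O2, 0 °C
Reagents that add atoms: hydrogen peroxide, OO
Why: Hydroboration–oxidation with 9-BBN takes the monosubstituted vinyl group far faster than the trisubstituted alkene and puts boron on the terminal carbon, leaving the C10 centre untouched.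

Step 2
Reactants: 3 (3S)-3,7-dimethyloct-6-ene-1,3-diol
Product: 4 (3S)-1-(tert-butyldiphenylsilyloxy)-3,7-dimethyloct-6-en-3-ol
Conditions: TBDPSCl, imidazole, CH2Cl2, 0 °C → rt
Reagents that add atoms: tert-butyldiphenylsilyl chloride, CC(C)(C)[Si](Cl)(c1ccccc1)c1ccccc1
Why: Silyl chloride/imidazole silylation selects the primary over the tertiary hydroxyl on steric grounds.

Step 3
Reactants: 4 (3S)-1-(tert-butyldiphenylsilyloxy)-3,7-dimethyloct-6-en-3-ol
Product: 7 lactol (5S)-5-[2-(tert-butyldiphenylsilyloxy)ethyl]-5-methyltetrahydrofuran-2-ol, via ozonide 5 (not isolated), via hydroxy aldehyde 6 (not isolated)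
Conditions: O3, CH2Cl2, −78 °C; PPh3, −78 °C → rt
Reagents that add atoms: ozone, [O-][O+]=O
Why: Ozonolysis with reductive work-up cleaves the only C=C bond to the C3 aldehyde, which the C10 hydroxyl traps as the five-membered lactol.

Step 4
Reactants: 7 lactol (5S)-5-[2-(tert-butyldiphenylsilyloxy)ethyl]-5-methyltetrahydrofuran-2-ol; 8 methyl 3,3-dimethoxypropanoate
Product: 10 aldol diol methyl (6S)-8-(tert-butyldiphenylsilyloxy)-2-(dimethoxymethyl)-3,6-dihydroxy-6-methyloctanoate, via lithium ester enolate 9 (not isolated)
Conditions: 8 (3.2 equiv), LiN(iPr)2 (3.0 equiv), THF, −78 °C; then 7, −78 → −40 °C; AcOH, −78 °C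
Reagents that add atoms: none
Why: Aldol addition of a preformed lithium ester enolate to a lactol: the first equivalent deprotonates the lactol and the excess captures its open hydroxy-aldehyde form at a temperature where the β-methoxy enolate does not yet lose methoxide; the new C3 and C4 centres are not controlled and need not be.

Step 5
Reactants: 10 aldol diol
Product: 12 hydroxy oxepene methyl (7S)-7-[2-(tert-butyldiphenylsilyloxy)ethyl]-4-hydroxy-7-methyl-4,5,6,7-tetrahydrooxepine-3-carboxylate, via acyclic (E)-β-methoxyacrylate 11 (not isolated)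
Conditions: PPTS (0.1 equiv), toluene, 5 Å MS, 80 °C
Reagents that add atoms: none
Why: Acid-catalysed loss of methanol gives the (E)-β-methoxyacrylate 11 (oxygen already cis to C3), and acid-catalysed transetherification of this vinylogous carbonate (conjugate addition–elimination) by the C10 hydroxyl, the only hydroxyl that can reach C5 in a ring larger than four, is pulled to the oxepene as the sieves take up methanol.

Step 6
Reactants: 12 hydroxy oxepene
Product: 13 methyl (7S)-4-acetoxy-7-[2-(tert-butyldiphenylsilyloxy)ethyl]-7-methyl-4,5,6,7-tetrahydrooxepine-3-carboxylate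
Conditions: Ac2O, pyridine, DMAP (cat.), CH2Cl2, 0 °C → rt
Reagents that add atoms: acetic anhydride, CC(=O)OC(C)=O
Why: DMAP-catalysed acetylation of the secondary allylic alcohol installs the leaving group that step 16 expels.

Step 7
Reactants: 13 oxepene acetate
Product: 14 methyl (7S)-4-acetoxy-7-(2-hydroxyethyl)-7-methyl-4,5,6,7-tetrahydrooxepine-3-carboxylate
Conditions: HF·pyridine, pyridine, THF, 0 °C → rt
Reagents that add atoms: none
Why: Fluoride cleavage of the silyl ether under buffered, non-basic conditions spares the acetate and the vinylogous carbonate.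

Step 8
Reactants: 14 primary alcohol
Product: 15 C8 aldehyde methyl (7S)-4-acetoxy-7-methyl-7-(2-oxoethyl)-4,5,6,7-tetrahydrooxepine-3-carboxylate
Conditions: Dess–Martin periodinane, NaHCO3, CH2Cl2, 0 °C → rt; used directly
Reagents that add atoms: none
Why: Dess–Martin oxidation is free of amine base, which matters because the aldehyde has the vinylogous carbonate oxygen on its β-carbon (C10) and would open by E1cB elimination.

Step 9
Reactants: 16 methyl acrylate; 17 (tert-butyldimethylsilyloxy)acetaldehyde
Product: 18 methyl 2-[2-(tert-butyldimethylsilyloxy)-1-hydroxyethyl]prop-2-enoate (racemic)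
Conditions: DABCO (0.5 equiv), 16 (3 equiv), dioxane/H2O, rt
Reagents that add atoms: none
Why: Morita–Baylis–Hillman reaction, for which α-alkoxy aldehydes are reactive partners; the carbinol centre is erased in step 11.

Step 10
Reactants: 18 Morita–Baylis–Hillman alcohol
Product: 19 methyl 2-[1-acetoxy-2-(tert-butyldimethylsilyloxy)ethyl]prop-2-enoate (racemic)
Conditions: Ac2O, pyridine, DMAP (cat.), CH2Cl2, 0 °C → rt
Reagents that add atoms: acetic anhydride, CC(=O)OC(C)=O
Why: Acetylation turns the allylic alcohol into a substrate for oxidative addition to zerovalent palladium.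

Step 11
Reactants: 19 allylic acetate
Product: 20 methyl (E)-4-(tert-butyldimethylsilyloxy)-2-[(4,4,5,5-tetramethyl-1,3,2-dioxaborolan-2-yl)methyl]but-2-enoate
Conditions: B2pin2, Pd2(dba)3 (2.5 mol %), toluene, 50 °C
Reagents that add atoms: bis(pinacolato)diboron, CC1(C)OB(OC1(C)C)B1OC(C)(C)C(C)(C)O1
Why: Palladium-catalysed allylic borylation (oxidative addition, transmetalation with the diboron, reductive elimination at the CH2 terminus) gives the 2-(methoxycarbonyl)allylboronate with the thermodynamically preferred (E) geometry, CH2OTBS cis to CH2B.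

Step 12
Reactants: 15 C8 aldehyde; 20 allylboronate
Product: 21 syn homoallylic alcohol (C7–C8 syn; 8R; hydroxy ester open)
Conditions: (S)-TRIP (10 mol %), toluene, 4 Å MS, 0 °C → rt; aq NaHCO3
Reagents that add atoms: none
Why: Chiral phosphoric acid catalysed allylboration through a closed chair: the γ-substituent cis to CH2B sits axial and gives the 7,8-syn adduct, the catalyst (hydrogen-bonded to a boronate oxygen and the formyl hydrogen) is chosen to direct attack to the Si face of the aldehyde (8R), and without strong acid or heat the γ-hydroxy ester stays open.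

Step 13
Reactants: 21 syn homoallylic alcohol
Product: 22 C8-O-TBS ether
Conditions: TBSOTf, 2,6-lutidine, CH2Cl2, −78 °C
Reagents that add atoms: tert-butyldimethylsilyl triflate, CC(C)(C)[Si](C)(C)OS(=O)(=O)C(F)(F)F
Why: Silyl triflate/lutidine silylation of the hindered secondary alcohol blocks lactonisation of O8 onto the C12 ester.

Step 14
Reactants: 22 bis-silyl ether
Product: 23 C6 primary alcohol
Conditions: HF·pyridine, pyridine, THF, 0 °C; crude carried on
Reagents that add atoms: none
Why: Buffered HF·pyridine cleaves the primary silyl ether much faster than the hindered secondary one (steric differentiation), and the freed γ-hydroxy ester is oxidised without storage so that it does not lactonise.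

Step 15
Reactants: 23 C6 primary alcohol
Product: 24 C6 aldehyde
Conditions: Dess–Martin periodinane, NaHCO3, CH2Cl2, 0 °C; used at once
Reagents that add atoms: none
Why: Buffered Dess–Martin oxidation forms the aldehyde without base, so the doubly activated C7 hydrogen is neither epimerised nor shifted into conjugation.

Step 16
Reactants: 24 C6 aldehyde
Product: 27 tricyclic C8-O-TBS lactone (11-oxabicyclo[4.4.1]undecene core; trans-fused α-methylene-γ-lactone), via samarium enolate 25 (not isolated), via samarium alkoxide 26 (not isolated)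
Conditions: SmI2 (2.5 equiv), THF (0.005 M), −78 → 0 °C; sat. NH4Cl; then PPTS (cat.), CH2Cl2, rt to complete lactonisation
Reagents that add atoms: none
Why: Proposed new method: SmI2 reduces the C6 aldehyde of 24 to a ketyl (the push-pull enol ether ester and the 2-substituted acrylate are far harder to reduce without additives), the ketyl carbon adds to C5, the β-carbon of the ring β-alkoxyacrylate, a second SmI2 turns the C4 radical into the samarium enolate 25, which expels the C3 acetate (both C3 epimers converge) to give the C3=C4 enoate 26, and the C6 samarium alkoxide then acylates on the C12 methyl ester. The closest known reactions are the SmI2 cyclisation of aldehydes onto acyclic (E)-β-alkoxyacrylates, which gives 2,3-trans oxepanes, and SmI2 ketyl–olefin coupling followed by β-elimination of an acetate; their combination on a cyclic, α-substituted acrylate is the untested part. The oxepane (O, C5, C6, C7, C8, C9, C10) closes by 7-exo-trig radical addition and thereby completes the bridged bicycle, and the γ-lactone closes by 5-exo-trig acyl substitution. C5 can only form on the face reached by the tether from C10, so it is set by the linalool-derived centre, and C6 is expected trans to C4 through the samarium-bridged arrangement of ketyl oxygen and ester carbonyl that operates for (E)-β-alkoxyacrylates, an arrangement that also puts the C6–O bond anti to the acrylate arm on C7 fixed in step 12. The step needs addition at C5 instead of attack on the C11 acrylate (which would demand a four-membered ring), elimination instead of protonation of the enolate (no proton source until the quench) and lactonisation onto C12 instead of onto the C4 ester (whose carbonyl lies in the plane of the new enoate, out of reach of a Bürgi–Dunitz approach by O6), while high dilution suppresses pinacol coupling.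

Step 17
Reactants: 28 tiglic acid
Product: 29 (E)-2-methylbut-2-en-1-ol
Conditions: LiAlH4, Et2O, 0 °C → rt
Reagents that add atoms: none
Why: Hydride reduction of the conjugated acid is a 1,2-reduction and keeps the (E) geometry.

Step 18
Reactants: 29 (E)-2-methylbut-2-en-1-ol
Product: 30 [(2R,3R)-2,3-dimethyloxiran-2-yl]methanol
Conditions: Ti(OiPr)4 (cat.), D-(−)-diisopropyl tartrate (cat.), t-BuOOH, 4 Å MS, CH2Cl2, −20 °C
Reagents that add atoms: tert-butyl hydroperoxide, CC(C)(C)OO
Why: Sharpless asymmetric epoxidation: the titanium–D-tartrate complex delivers oxygen to the face of the (E)-allylic alcohol that gives the (2R,3R)-epoxy alcohol, and the cis relation of the two methyl groups follows from the stereospecific syn addition to the (E)-alkene.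

Step 19
Reactants: 30 epoxy alcohol
Product: 31 (2S,3R)-2,3-dimethyloxirane-2-carboxylic acid
Conditions: TEMPO (cat.), PhI(OAc)2 (2.2 equiv), MeCN/H2O, rt
Reagents that add atoms: water, O
Why: TEMPO/PhI(OAc)2 oxidation takes the primary alcohol through the aldehyde hydrate to the acid without opening the epoxide; the label at C2 changes from R to S only because the substituent priorities change.

Step 20
Reactants: 27 tricyclic C8-O-TBS lactone
Product: 32 tricyclic C8 alcohol
Conditions: HF·pyridine, THF, 0 °C → rt
Reagents that add atoms: none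
Why: Fluoride cleavage of the secondary silyl ether is tolerated by the α-methylene lactone, the enoate and the bridging ether.

Step 21
Reactants: 32 tricyclic C8 alcohol; 31 (2S,3R)-2,3-dimethyloxirane-2-carboxylic acid
Product: 34 target CNP0240298.1, via mixed anhydride 33 (not isolated)
Conditions: 31, 2,4,6-trichlorobenzoyl chloride, Et3N, THF, rt; then 32, DMAP, toluene, rt
Reagents that add atoms: none
Why: Yamaguchi esterification: DMAP attacks the less hindered epoxy-acyl carbonyl of mixed anhydride 33 and transfers it to the C8 hydroxyl with retention at every centre.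

## Compound list

1 | (S)-(+)-linalool, (3S)-3,7-dimethylocta-1,6-dien-3-ol | C=C[C@](O)(C)CCC=C(C)C | starting material
2 | 9-(3-hydroxy-3,7-dimethyloct-6-en-1-yl)-9-borabicyclo[3.3.1]nonane, carbinol centre as in 1 | B1(CC[C@](O)(C)CCC=C(C)C)C2CCCC1CCC2 | intermediate
3 | (3S)-3,7-dimethyloct-6-ene-1,3-diol | OCC[C@](O)(C)CCC=C(C)C | intermediate
4 | (3S)-1-(tert-butyldiphenylsilyloxy)-3,7-dimethyloct-6-en-3-ol | CC(C)(C)[Si](c1ccccc1)(c1ccccc1)OCC[C@](O)(C)CCC=C(C)C | intermediate
5 | ozonide of 4, 3-[(3S)-5-(tert-butyldiphenylsilyloxy)-3-hydroxy-3-methylpentyl]-5,5-dimethyl-1,2,4-trioxolane | CC(C)(C)[Si](c1ccccc1)(c1ccccc1)OCC[C@](O)(C)CCC1OOC(C)(C)O1 | intermediate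
6 | (4S)-6-(tert-butyldiphenylsilyloxy)-4-hydroxy-4-methylhexanal | CC(C)(C)[Si](c1ccccc1)(c1ccccc1)OCC[C@](O)(C)CCC=O | intermediate
7 | (5S)-5-[2-(tert-butyldiphenylsilyloxy)ethyl]-5-methyltetrahydrofuran-2-ol (lactol, both anomers) | CC(C)(C)[Si](c1ccccc1)(c1ccccc1)OCC[C@]1(C)CCC(O)O1 | intermediate
8 | methyl 3,3-dimethoxypropanoate | COC(=O)CC(OC)OC | starting material
9 | lithium enolate of 8 (lithium 1,3,3-trimethoxyprop-1-en-1-olate) | [Li+].COC([O-])=CC(OC)OC | intermediate
10 | methyl (6S)-8-(tert-butyldiphenylsilyloxy)-2-(dimethoxymethyl)-3,6-dihydroxy-6-methyloctanoate (C2/C3 mixture; target C4/C3) | CC(C)(C)[Si](c1ccccc1)(c1ccccc1)OCC[C@](O)(C)CCC(O)C(C(=O)OC)C(OC)OC | intermediate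
11 | methyl (2E,6S)-8-(tert-butyldiphenylsilyloxy)-3,6-dihydroxy-2-(methoxymethylidene)-6-methyloctanoate (C3 mixture) | CC(C)(C)[Si](c1ccccc1)(c1ccccc1)OCC[C@](O)(C)CCC(O)/C(C(=O)OC)=C\OC | intermediate
12 | methyl (7S)-7-[2-(tert-butyldiphenylsilyloxy)ethyl]-4-hydroxy-7-methyl-4,5,6,7-tetrahydrooxepine-3-carboxylate (ring C4 = target C3, mixture) | CC(C)(C)[Si](c1ccccc1)(c1ccccc1)OCC[C@]1(C)CCC(O)C(C(=O)OC)=CO1 | intermediate
13 | methyl (7S)-4-acetoxy-7-[2-(tert-butyldiphenylsilyloxy)ethyl]-7-methyl-4,5,6,7-tetrahydrooxepine-3-carboxylate | CC(C)(C)[Si](c1ccccc1)(c1ccccc1)OCC[C@]1(C)CCC(OC(C)=O)C(C(=O)OC)=CO1 | intermediate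
14 | methyl (7S)-4-acetoxy-7-(2-hydroxyethyl)-7-methyl-4,5,6,7-tetrahydrooxepine-3-carboxylate | OCC[C@]1(C)CCC(OC(C)=O)C(C(=O)OC)=CO1 | intermediate
15 | methyl (7S)-4-acetoxy-7-methyl-7-(2-oxoethyl)-4,5,6,7-tetrahydrooxepine-3-carboxylate (C8 aldehyde) | O=CC[C@]1(C)CCC(OC(C)=O)C(C(=O)OC)=CO1 | intermediate
16 | methyl acrylate | C=CC(=O)OC | starting material
17 | (tert-butyldimethylsilyloxy)acetaldehyde | O=CCO[Si](C)(C)C(C)(C)C | starting material
18 | methyl 2-[2-(tert-butyldimethylsilyloxy)-1-hydroxyethyl]prop-2-enoate (racemic) | C=C(C(=O)OC)C(O)CO[Si](C)(C)C(C)(C)C | intermediate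
19 | methyl 2-[1-acetoxy-2-(tert-butyldimethylsilyloxy)ethyl]prop-2-enoate (racemic) | C=C(C(=O)OC)C(OC(C)=O)CO[Si](C)(C)C(C)(C)C | intermediate
20 | methyl (E)-4-(tert-butyldimethylsilyloxy)-2-[(4,4,5,5-tetramethyl-1,3,2-dioxaborolan-2-yl)methyl]but-2-enoate (CH2OTBS cis to CH2B) | COC(=O)/C(CB1OC(C)(C)C(C)(C)O1)=C/CO[Si](C)(C)C(C)(C)C | intermediate
21 | methyl (7S)-4-acetoxy-7-[(2R,3S)-3-(tert-butyldimethylsilyloxymethyl)-2-hydroxy-4-(methoxycarbonyl)pent-4-en-1-yl]-7-methyl-4,5,6,7-tetrahydrooxepine-3-carboxylate (C7–C8 syn, 8R, 10S) | C=C(C(=O)OC)[C@@H](CO[Si](C)(C)C(C)(C)C)[C@H](O)C[C@]1(C)CCC(OC(C)=O)C(C(=O)OC)=CO1 | intermediate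
22 | C8-O-TBS ether of 21 (side chain 2R,3S) | C=C(C(=O)OC)[C@@H](CO[Si](C)(C)C(C)(C)C)[C@H](O[Si](C)(C)C(C)(C)C)C[C@]1(C)CCC(OC(C)=O)C(C(=O)OC)=CO1 | intermediate
23 | C6 primary alcohol: 22 with CH2OH in place of CH2OTBS on C7 | C=C(C(=O)OC)[C@@H](CO)[C@H](O[Si](C)(C)C(C)(C)C)C[C@]1(C)CCC(OC(C)=O)C(C(=O)OC)=CO1 | intermediate
24 | C6 aldehyde: 22 with CHO on C7 (side chain 2R,3R; C8-O-TBS, C3 acetate) | C=C(C(=O)OC)[C@@H](C=O)[C@H](O[Si](C)(C)C(C)(C)C)C[C@]1(C)CCC(OC(C)=O)C(C(=O)OC)=CO1 | intermediate
25 | cyclised samarium enolate–alkoxide (C5–C6 bond formed, C4 enolate, C3 acetate still present; trivalent samarium on both oxygens) | [Sm+3].[Sm+3].[I-].[I-].[I-].[I-].[O-][C@H]2[C@H](C(=C)C(=O)OC)[C@H](O[Si](C)(C)C(C)(C)C)C[C@]1(C)CCC(OC(C)=O)C(=C([O-])OC)[C@H]2O1 | intermediate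
26 | samarium C6 alkoxide of the bicyclic hydroxy enoate (C3=C4 formed, lactone still open) | [Sm+3].[I-].[I-].[O-][C@H]2[C@H](C(=C)C(=O)OC)[C@H](O[Si](C)(C)C(C)(C)C)C[C@]1(C)CCC=C(C(=O)OC)[C@H]2O1 | intermediate
27 | tricyclic lactone: target skeleton with OTBS on C8 (5R, 6S, 8R, 10S; lactone trans-fused at C6/C7) | C=C1C(=O)O[C@H]2[C@H]1[C@H](O[Si](C)(C)C(C)(C)C)C[C@]1(C)CCC=C(C(=O)OC)[C@H]2O1 | intermediate
28 | tiglic acid, (E)-2-methylbut-2-enoic acid | C/C=C(\C)C(=O)O | starting material
29 | (E)-2-methylbut-2-en-1-ol | C/C=C(\C)CO | intermediate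
30 | [(2R,3R)-2,3-dimethyloxiran-2-yl]methanol (methyl groups cis) | OC[C@@]1(C)O[C@@H]1C | intermediate
31 | (2S,3R)-2,3-dimethyloxirane-2-carboxylic acid (methyl groups cis) | OC(=O)[C@@]1(C)O[C@@H]1C | intermediate
32 | tricyclic C8 alcohol: target skeleton with free OH on C8 (5R, 6S, 7R, 8R, 10S) | C=C1C(=O)O[C@H]2[C@H]1[C@H](O)C[C@]1(C)CCC=C(C(=O)OC)[C@H]2O1 | intermediate
33 | (2S,3R)-2,3-dimethyloxirane-2-carboxylic 2,4,6-trichlorobenzoic anhydride | O=C(OC(=O)[C@@]1(C)O[C@@H]1C)c1c(Cl)cc(Cl)cc1Cl | intermediate
34 | CNP0240298.1 (5R, 6S, 7R, 8R, 10S; (2S,3R)-epoxy ester on C8) | C=C1C(=O)O[C@H]2[C@H]1[C@H](OC(=O)[C@@]1(C)O[C@@H]1C)C[C@]1(C)CCC=C(C(=O)OC)[C@H]2O1 | target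

## Step count and risks

Total: 21 steps. Longest linear sequence: 15 steps (1 to 34 through steps 1–8, 12–16, 20 and 21).

Step 16. What may go wrong: reduction or pinacol coupling of the aldehyde outruns addition to the hindered ring acrylate, the samarium enolate is protonated or fragments instead of expelling acetate cleanly, or the face selectivity at C6 is poor. Fallback, from 24 and back at 27: the cascade is taken apart into operations that are each known. SmI2 with methanol as proton source in THF at 0 °C (the established protic ketyl–olefin cyclisation onto β-alkoxyacrylates) deliberately protonates the enolate, and the crude hydroxy ester is closed with PPTS to the saturated acetoxy ester lactone F1. DBU in CH2Cl2 then removes acetic acid by E1cB elimination and gives 27.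

Step 5. What may go wrong: the hindered tertiary hydroxyl does not displace methanol at C5, so the reaction stops at the acyclic methoxyacrylate, or acid-induced ionisation at C3 or C10 diverts material to tetrahydrofurans. Fallback, from 4 and back at 12: the ring is closed by irreversible vinylic substitution under base instead of acid-catalysed exchange. Compound 4 is silylated at the tertiary hydroxyl (TMSCl, imidazole) to the trimethylsilyl ether F2, and ozonolysis (O3, then PPh3) gives the free aldehyde F3. A MgI2-promoted iodo-aldol reaction with methyl propiolate gives the (Z)-β-iodoacrylate carbinol F4, and brief treatment with HF·pyridine frees the tertiary hydroxyl to give the iodo diol F5. Cs2CO3 in MeCN then closes the oxepene by addition–elimination at C5 with loss of iodide and gives 12.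

Step 12. What may go wrong: the ester-deactivated, γ-substituted pinacol boronate adds too slowly under the weak chiral acid, facial control at C8 is eroded by the C10 centre, or the aldehyde opens by E1cB elimination during a long reaction. Fallback, from 19 and back at 21: catalyst control is replaced by reagent control with a more Lewis acidic boronate. Palladium-catalysed borylation of 19 with B2(OH)4 (Pd2(dba)3, DMSO/MeOH) gives the allylboronic acid F6, and esterification with (R,R)-diisopropyl tartrate over MgSO4 gives the tartrate boronate F7. Uncatalysed addition of this reagent to 15 in toluene over 4 Å MS from −78 °C leads to 21; the tartrate is expected to direct attack to the Si face and the closed chair again gives the syn relation.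

Further compounds
F1 | step 16 | C4-protonated cyclisation product: tricyclic lactone with saturated C4 ester and C3 acetate, OTBS on C8 (C3 and C4 as mixtures) | C=C1C(=O)O[C@H]2[C@H]1[C@H](O[Si](C)(C)C(C)(C)C)C[C@]1(C)CCC(OC(C)=O)C(C(=O)OC)[C@H]2O1
F2 | step 5 | (3S)-1-(tert-butyldiphenylsilyloxy)-3,7-dimethyl-3-(trimethylsilyloxy)oct-6-ene | CC(C)(C)[Si](c1ccccc1)(c1ccccc1)OCC[C@](O[Si](C)(C)C)(C)CCC=C(C)C
F3 | step 5 | (4S)-6-(tert-butyldiphenylsilyloxy)-4-methyl-4-(trimethylsilyloxy)hexanal | CC(C)(C)[Si](c1ccccc1)(c1ccccc1)OCC[C@](O[Si](C)(C)C)(C)CCC=O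
F4 | step 5 | methyl (2Z,6S)-8-(tert-butyldiphenylsilyloxy)-3-hydroxy-2-(iodomethylidene)-6-methyl-6-(trimethylsilyloxy)octanoate (C3 mixture) | CC(C)(C)[Si](c1ccccc1)(c1ccccc1)OCC[C@](O[Si](C)(C)C)(C)CCC(O)/C(C(=O)OC)=C/I
F5 | step 5 | methyl (2Z,6S)-8-(tert-butyldiphenylsilyloxy)-3,6-dihydroxy-2-(iodomethylidene)-6-methyloctanoate (C3 mixture) | CC(C)(C)[Si](c1ccccc1)(c1ccccc1)OCC[C@](O)(C)CCC(O)/C(C(=O)OC)=C/I
F6 | step 12 | [(E)-4-(tert-butyldimethylsilyloxy)-2-(methoxycarbonyl)but-2-en-1-yl]boronic acid | COC(=O)/C(CB(O)O)=C/CO[Si](C)(C)C(C)(C)C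
F7 | step 12 | diisopropyl (4R,5R)-2-[(E)-4-(tert-butyldimethylsilyloxy)-2-(methoxycarbonyl)but-2-en-1-yl]-1,3,2-dioxaborolane-4,5-dicarboxylate | COC(=O)/C(CB1O[C@@H](C(=O)OC(C)C)[C@H](C(=O)OC(C)C)O1)=C/CO[Si](C)(C)C(C)(C)C
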